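**Retrosynthetic overview**
1. The aryl ether C11–O is made last (umbelliferone plus a decalin diol, Mitsunobu reaction); the axial C3 carbinol comes from a C3 ketone and a bulky hydride.
2. Ring B is cut at C6–C7 and C8–C9 into propyne and a cyclobutanone fused to ring A: nickel-catalysed insertion of the alkyne into the C6–C9 bond (two-carbon ring expansion, formal [4+2]).
3. Enabling feature: ring B is a 3-methylcyclohex-2-enone whose carbonyl carbon C6 and sp3 carbon C9 both sit on the ring-fusion bond C5–C10. C6(=O)–C5–C10–C9 can therefore exist as a strained four-membered ketone on ring A, and C7H=C8(CH3) is exactly propyne. C5 is α to the ketone, so the cis fusion imposed by the four-membered ring can be turned into the trans-decalin afterwards.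
4. The cyclobutanone comes from the ring A alkene and dichloroketene ([2+2], sets C5 and C10), then C9 alkylation (CH2OBn). The ring A alkene comes from 4-methylcyclohex-2-en-1-one by gem-dimethylation and CBS reduction; its C3 carbinol relays the absolute configuration and is inverted at the end.
5. Order of ring formation: ring A (bought) → four-membered ring (step 4) → ring B (step 7); the coumarin is attached last.

Key step: step 7

Remark: drimane numbering is used throughout (ring A = C1–C5, C10; ring B = C5–C10; C11 = CH2O). 4-Methylcyclohex-2-en-1-one is assumed to be a catalogue compound (otherwise one extra step from 4-methylanisole by Birch reduction and hydrolysis).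

**Step 1**
Reactants: 1 4-methylcyclohex-2-en-1-one
Product: 2 2,2,4-trimethylcyclohex-3-en-1-one
Conditions: t-BuOK (2.5 equiv), MeI (3 equiv), t-BuOH/THF, 0 °C → rt
Reagents that add atoms: iodomethane, CI
Why: Deconjugative α,α-dimethylation of an enone: t-BuOK gives the extended dienolate, which is methylated twice at the α-carbon (the second time via the β,γ-enone), so the alkene ends as C5=C10 next to the new quaternary C4; the product is achiral.

**Step 2**
Reactants: 2 2,2,4-trimethylcyclohex-3-en-1-one
Product: 3 (R)-2,2,4-trimethylcyclohex-3-en-1-ol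
Conditions: (S)-2-methyl-CBS-oxazaborolidine (20 mol %), catecholborane, toluene, −78 °C
Reagents that add atoms: none
Why: Corey–Bakshi–Shibata reduction: with the quaternary C4 as the large flank and the C2 methylene as the small one, the (S)-oxazaborolidine should give the (R)-carbinol at C3 (same sense as for pinacolone), and catecholborane at low temperature spares the alkene; this centre is a relay that steers step 4 and is inverted in steps 10 and 11.

**Step 3**
Reactants: 3 (R)-2,2,4-trimethylcyclohex-3-en-1-ol
Product: 4 (R)-tert-butyldimethyl[(2,2,4-trimethylcyclohex-3-en-1-yl)oxy]silane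
Conditions: TBSOTf, 2,6-lutidine, CH2Cl2, 0 °C
Reagents that add atoms: tert-butyldimethylsilyl triflate, CC(C)(C)[Si](C)(C)OS(=O)(=O)C(F)(F)F
Why: Silyl ether formation with the triflate, as needed for a hindered neopentyl-type secondary alcohol; the bulky OTBS group is the control element for step 4 and C3 is unchanged.

**Step 4**
Reactants: 4 (R)-TBS ether of the ring A alkene
Product: 5 (1R,4R,6S)-4-[(tert-butyldimethylsilyl)oxy]-8,8-dichloro-1,5,5-trimethylbicyclo[4.2.0]octan-7-one
Conditions: Cl3CCOCl, Zn–Cu couple, POCl3, Et2O, rt → 35 °C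
Reagents that add atoms: trichloroacetyl chloride, ClC(=O)C(Cl)(Cl)Cl (turned by zinc into dichloroketene, ClC(Cl)=C=O, which is what adds)
Why: Ketene–alkene [2+2] cycloaddition: dichloroketene adds suprafacially (cis fusion, C5–H and C10–CH3 cis), its carbonyl carbon bonding to the less substituted alkene carbon C5, and it should add anti to OTBS because in the half-chair with equatorial OTBS the pseudoaxial C4 methyl group shields the OTBS face; this fixes C5 and C10 relative to C3.

**Step 5**
Reactants: 5 dichlorocyclobutanone
Product: 6 (1S,4R,6R)-4-[(tert-butyldimethylsilyl)oxy]-1,5,5-trimethylbicyclo[4.2.0]octan-7-one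
Conditions: Zn dust, AcOH, rt
Reagents that add atoms: none
Why: Zinc reduction of the α,α-dichloroketone to the parent cyclobutanone; no stereocentre is involved.

**Step 6**
Reactants: 6 cis-fused cyclobutanone
Product: 8 (1R,4R,6R,8R)-8-[(benzyloxy)methyl]-4-[(tert-butyldimethylsilyl)oxy]-1,5,5-trimethylbicyclo[4.2.0]octan-7-one, via lithium enolate 7 (not isolated)
Conditions: LiN(i-Pr)2, THF, −78 °C (ketone added to base); then BnOCH2Cl, −78 → −30 °C
Reagents that add atoms: benzyl chloromethyl ether, ClCOCc1ccccc1
Why: Kinetic enolate alkylation: LiN(i-Pr)2 removes a proton from the accessible C9 methylene and not from the C5 methine shielded by the gem-dimethyl group, and the electrophile should enter C9 on the convex face of the cis-fused bicycle, cis to the angular methyl group and away from ring A, which is also the more stable C9 epimer.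

**Step 7**
Reactants: 8 benzyloxymethyl cyclobutanone; 9 propyne
Product: 12 (4R,4aS,7R,8aR)-4-[(benzyloxy)methyl]-7-[(tert-butyldimethylsilyl)oxy]-3,4a,8,8-tetramethyl-4a,5,6,7,8,8a-hexahydronaphthalen-1(4H)-one (cis-fused), via oxanickelacycle 10 (not isolated), via nickelacycloheptenone 11 (not isolated)
Conditions: Ni(cod)2 (10 mol %), PCy3 (20 mol %), propyne (3–5 equiv, slow addition as a THF solution), toluene, 60–80 °C
Reagents that add atoms: none
Why: Proposed new method: zerovalent nickel should couple the strained C6 carbonyl of 8 with propyne by oxidative cyclisation (C6–C7 bond, nickel on the methyl-bearing carbon C8) to the spiro oxanickelacyclopentene 10, strain-driven β-carbon elimination then cleaves C6–C9 to the seven-membered nickelacycle 11, and C(sp2)–C(sp3) reductive elimination forms C8–C9 and releases the cyclohexenone. The closest known reaction type is the Ni(cod)2/phosphine-catalysed intermolecular [4+2] insertion of internal alkynes into 3-substituted cyclobutanones and azetidin-3-ones; it has not been shown for an acyl–CH(R) bond of a ring-fused α,α'-disubstituted cyclobutanone or with a terminal alkyne, hence the label. Ring B is closed in the reductive elimination from the seven-membered metallacycle, the overall mode being a two-carbon ring expansion (formal [4+2]) of the four-membered ring. No new stereocentre is created: C9 should be carried through with retention (β-carbon elimination and reductive elimination are both retentive at sp3 carbon) and C5 and C10 are untouched, so 12 keeps the cis ring fusion of 8. Two selectivities are needed: cleavage of C6–C9 and not C6–C5, expected because a nickel–C5 bond would lie between the quaternary carbons C4 and C10 whereas C9 has only one quaternary neighbour; and C–C bond formation at the unsubstituted alkyne terminus, the usual sense for nickel-mediated carbonyl–alkyne oxidative cyclisation, which puts H on C7 and CH3 on C8. Slow addition of propyne is meant to hold back alkyne oligomerisation.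

**Step 8**
Reactants: 12 cis-fused enone
Product: 13 (4R,4aS,7R,8aS)-4-[(benzyloxy)methyl]-7-[(tert-butyldimethylsilyl)oxy]-3,4a,8,8-tetramethyl-4a,5,6,7,8,8a-hexahydronaphthalen-1(4H)-one (trans-fused)
Conditions: K2CO3, MeOH, rt
Reagents that add atoms: none
Why: Base-mediated epimerisation at C5 through the cross-conjugated enolate, expected to favour the trans-fused decalin as for other cis-fused 6-oxo decalins and 7-en-6-one steroids; C9 is only vinylogously acidic and should be left alone by carbonate at room temperature.

**Step 9**
Reactants: 13 trans-fused enone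
Product: 14 (4R,4aS,7R,8aS)-4-[(benzyloxy)methyl]-7-hydroxy-3,4a,8,8-tetramethyl-4a,5,6,7,8,8a-hexahydronaphthalen-1(4H)-one
Conditions: HF·pyridine, THF, 0 → 40 °C
Reagents that add atoms: none
Why: Fluoride cleavage of the hindered secondary silyl ether under acidic conditions that avoid base at the γ-position of the enone; no stereocentre changes.

**Step 10**
Reactants: 14 equatorial C3 alcohol
Product: 15 (4R,4aS,8aS)-4-[(benzyloxy)methyl]-3,4a,8,8-tetramethyl-4a,5,6,8a-tetrahydronaphthalene-1,7(4H,8H)-dione
Conditions: Dess–Martin periodinane, NaHCO3, CH2Cl2, rt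
Reagents that add atoms: none
Why: Dess–Martin oxidation of the C3 alcohol to the ketone, which erases the relay stereocentre; the conditions are neutral, so C5 and C9 should hold.

**Step 11**
Reactants: 15 3,6-dione
Product: 16 (4R,4aS,7S,8aS)-4-[(benzyloxy)methyl]-7-hydroxy-3,4a,8,8-tetramethyl-4a,5,6,7,8,8a-hexahydronaphthalen-1(4H)-one
Conditions: LiBH(s-Bu)3 (L-Selectride, 1.1 equiv), THF, −78 °C; then H2O
Reagents that add atoms: none
Why: Diastereoselective ketone reduction with a bulky hydride: LiBH(s-Bu)3 should attack the 4,4-dimethyl-3-ketone of the trans-decalin along the equatorial trajectory and give the axial alcohol, trans to the C10 methyl group (the target configuration at C3), the saturated ketone reacting before the hindered β,β-disubstituted enone.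

**Step 12**
Reactants: 16 axial C3 alcohol
Product: 17 (4R,4aS,7S,8aS)-7-hydroxy-4-(hydroxymethyl)-3,4a,8,8-tetramethyl-4a,5,6,7,8,8a-hexahydronaphthalen-1(4H)-one
Conditions: BCl3, pentamethylbenzene, CH2Cl2, −78 °C
Reagents that add atoms: none
Why: Lewis acid debenzylation with pentamethylbenzene as cation scavenger, a non-reductive method that leaves the enone alkene intact; no stereocentre changes.

**Step 13**
Reactants: 17 diol; 18 umbelliferone (7-hydroxy-2H-chromen-2-one)
Product: 19 ferocaulidin, 7-{[(1R,4aS,6S,8aS)-6-hydroxy-2,5,5,8a-tetramethyl-4-oxo-1,4,4a,5,6,7,8,8a-octahydronaphthalen-1-yl]methoxy}-2H-chromen-2-one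
Conditions: PPh3, DIAD, THF, 0 °C → rt
Reagents that add atoms: none
Why: Mitsunobu etherification: the primary C11 alcohol is activated in preference to the hindered axial C3 alcohol and is displaced by the acidic phenol (C11 is not a stereocentre), under neutral conditions that spare the base-sensitive γ-position of the enone.

**Compound list**
1 | 4-methylcyclohex-2-en-1-one | CC1CCC(=O)C=C1 | starting material
2 | 2,2,4-trimethylcyclohex-3-en-1-one | CC1=CC(C)(C)C(=O)CC1 | intermediate
3 | (R)-2,2,4-trimethylcyclohex-3-en-1-ol | CC1=CC(C)(C)[C@H](O)CC1 | intermediate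
4 | (R)-tert-butyldimethyl[(2,2,4-trimethylcyclohex-3-en-1-yl)oxy]silane | CC1=CC(C)(C)[C@H](O[Si](C)(C)C(C)(C)C)CC1 | intermediate
5 | (1R,4R,6S)-4-(TBS-oxy)-8,8-dichloro-1,5,5-trimethylbicyclo[4.2.0]octan-7-one (cis-fused; OTBS cis to the angular methyl) | C[C@@]12CC[C@@H](O[Si](C)(C)C(C)(C)C)C(C)(C)[C@@H]1C(=O)C2(Cl)Cl | intermediate
6 | (1S,4R,6R)-4-(TBS-oxy)-1,5,5-trimethylbicyclo[4.2.0]octan-7-one | C[C@@]12CC[C@@H](O[Si](C)(C)C(C)(C)C)C(C)(C)[C@@H]1C(=O)C2 | intermediate
7 | lithium enolate of 6 (C6=C9) | C[C@@]12CC[C@@H](O[Si](C)(C)C(C)(C)C)C(C)(C)[C@@H]1C([O-])=C2.[Li+] | intermediate (not isolated)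
8 | (1R,4R,6R,8R)-8-[(benzyloxy)methyl]-4-(TBS-oxy)-1,5,5-trimethylbicyclo[4.2.0]octan-7-one (CH2OBn cis to the angular methyl) | C[C@@]12CC[C@@H](O[Si](C)(C)C(C)(C)C)C(C)(C)[C@@H]1C(=O)[C@H]2COCc1ccccc1 | intermediate
9 | propyne | CC#C | starting material
10 | spiro oxanickelacyclopentene from 8 and propyne (PCy3 on nickel not drawn; C6 configuration open) | CC1=CC2(O[Ni]1)[C@H]3C(C)(C)[C@H](O[Si](C)(C)C(C)(C)C)CC[C@@]3(C)[C@@H]2COCc2ccccc2 | intermediate (not isolated)
11 | seven-membered nickelacycle, Ni bound to C8 and C9 (PCy3 on nickel not drawn) | CC1=CC(=O)[C@H]2C(C)(C)[C@H](O[Si](C)(C)C(C)(C)C)CC[C@@]2(C)[C@@H]([Ni]1)COCc1ccccc1 | intermediate (not isolated)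
12 | (4R,4aS,7R,8aR)-4-[(benzyloxy)methyl]-7-(TBS-oxy)-3,4a,8,8-tetramethyl-4a,5,6,7,8,8a-hexahydronaphthalen-1(4H)-one (cis-fused) | CC1=CC(=O)[C@H]2C(C)(C)[C@H](O[Si](C)(C)C(C)(C)C)CC[C@@]2(C)[C@@H]1COCc1ccccc1 | intermediate
13 | (4R,4aS,7R,8aS)-4-[(benzyloxy)methyl]-7-(TBS-oxy)-3,4a,8,8-tetramethyl-4a,5,6,7,8,8a-hexahydronaphthalen-1(4H)-one (trans-fused) | CC1=CC(=O)[C@@H]2C(C)(C)[C@H](O[Si](C)(C)C(C)(C)C)CC[C@@]2(C)[C@@H]1COCc1ccccc1 | intermediate
14 | (4R,4aS,7R,8aS)-4-[(benzyloxy)methyl]-7-hydroxy-3,4a,8,8-tetramethyl-4a,5,6,7,8,8a-hexahydronaphthalen-1(4H)-one (equatorial OH) | CC1=CC(=O)[C@@H]2C(C)(C)[C@H](O)CC[C@@]2(C)[C@@H]1COCc1ccccc1 | intermediate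
15 | (4R,4aS,8aS)-4-[(benzyloxy)methyl]-3,4a,8,8-tetramethyl-4a,5,6,8a-tetrahydronaphthalene-1,7(4H,8H)-dione | CC1=CC(=O)[C@@H]2C(C)(C)C(=O)CC[C@@]2(C)[C@@H]1COCc1ccccc1 | intermediate
16 | (4R,4aS,7S,8aS)-4-[(benzyloxy)methyl]-7-hydroxy-3,4a,8,8-tetramethyl-4a,5,6,7,8,8a-hexahydronaphthalen-1(4H)-one (axial OH) | CC1=CC(=O)[C@@H]2C(C)(C)[C@@H](O)CC[C@@]2(C)[C@@H]1COCc1ccccc1 | intermediate
17 | (4R,4aS,7S,8aS)-7-hydroxy-4-(hydroxymethyl)-3,4a,8,8-tetramethyl-4a,5,6,7,8,8a-hexahydronaphthalen-1(4H)-one | CC1=CC(=O)[C@@H]2C(C)(C)[C@@H](O)CC[C@@]2(C)[C@@H]1CO | intermediate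
18 | umbelliferone (7-hydroxy-2H-chromen-2-one) | O=c1ccc2ccc(O)cc2o1 | starting material
19 | ferocaulidin | CC1=CC(=O)[C@@H]2C(C)(C)[C@@H](O)CC[C@@]2(C)[C@@H]1COc1ccc2ccc(=O)oc2c1 | target

**Totals and risks**
Total step count: 13. Longest linear sequence: 13 steps (1 → 19).

Steps most likely to fail:

Step 7 (labelled proposed new method). Propyne may oligomerise faster than the hindered cyclobutanone carbonyl enters the oxidative cyclisation. The C9–nickel intermediate may also be lost through β-hydride or β-alkoxide elimination towards C11, or the wrong acyl–carbon bond (C6–C5) may be cleaved. The fallback uses known reaction types, sets out from 8 and comes back at 12. Addition of (Z)-CH3CH=CHMgBr with CeCl3 (THF, −78 °C) to the cyclobutanone carbonyl should give the tertiary 1-(prop-1-enyl)cyclobutanol F1. KH and 18-crown-6 in THF should then trigger the oxyanion-accelerated 1,3-shift (two-carbon ring expansion of a 1-alkenylcyclobutanolate to a cyclohexanone enolate), and trapping with Me3SiCl should give the ring-expanded trimethylsilyl enol ether F2. Saegusa–Ito dehydrogenation with Pd(OAc)2 in MeCN installs the C7=C8 double bond and returns to 12.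

Step 8. The cis/trans equilibrium at C5 may be slow or not far enough on the trans side, and competing γ-deprotonation may erode C9 or expel benzyl alcohol by vinylogous E1cB elimination. The fallback replaces equilibration by kinetic control, sets out from 12 and comes back at 13. α'-Deprotonation with LiN(i-Pr)2 and Me3SiCl (THF, −78 °C) should give the cross-conjugated trimethylsilyl dienol ether F3 (C5=C6). Fluoride-triggered protonation at low temperature (Bu4NF, AcOH, THF, −78 °C) should then deliver the proton to C5 on the face opposite to the angular C10 methyl group.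

Step 13. SN2 displacement at the β-branched primary carbon C11 may be slow, and the activated alcohol may instead be diverted to elimination towards C9, the γ-position of the enone. The fallback forms the aryl–oxygen bond instead of the alkyl–oxygen bond, sets out from 17 and comes back at 19: palladium-catalysed C–O coupling of the primary alcohol with 7-bromocoumarin (Pd2(dba)3, t-BuBrettPhos, Cs2CO3, toluene, 60–80 °C). No new compound is made on this fallback (F0).

**Further compounds**
F1 | step 7 | tertiary cyclobutanol from 8, C6 carrying OH and a (Z)-prop-1-enyl group (either C6 epimer) | C[C@@]12CC[C@@H](O[Si](C)(C)C(C)(C)C)C(C)(C)[C@@H]1C(O)(/C=C\C)[C@H]2COCc1ccccc1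
F2 | step 7 | trimethylsilyl enol ether (C6=C7) of the ring-expanded cis-fused ketone, C8 epimers | CC1C=C(O[Si](C)(C)C)[C@H]2C(C)(C)[C@H](O[Si](C)(C)C(C)(C)C)CC[C@@]2(C)[C@@H]1COCc1ccccc1
F3 | step 8 | cross-conjugated trimethylsilyl dienol ether of 12 (C5=C6, C7=C8) | CC1=CC(O[Si](C)(C)C)=C2C(C)(C)[C@H](O[Si](C)(C)C(C)(C)C)CC[C@@]2(C)[C@@H]1COCc1ccccc1
F0 | step 13 | none | none
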